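**Retrosynthetic overview**

1. Locants follow the target name (C3 isopropyl carbinol, C3a ring-fusion CH, C4 ester carbon, C6 methylidene carbon, C7 free carbinol, C8 CH2, C8a methyl-bearing carbon). The vanillate on C4 is attached last, and the isopropyl group on C3 comes from a Grignard addition to a C3 ketone, which leaves a trans-fused hydroazulenone carrying both secondary carbinols and the exocyclic alkene.
2. Key disconnection: the seven-membered ring is cut at C7–C8 and C3a–C4 at once. Forward, CrCl2 reverses the polarity of a C–Br and a C–I bond on one cyclopentanone (C3a enolate, C8 alkylchromium), and both add to the two aldehydes of 2-methylidenebutanedial in a reductive [3+4] annulation.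
3. Feature that allows this: in the seven-membered ring the carbinol carbons C4 and C7 stand 1,4 across C5–C6(=CH2), a latent 1,4-dialdehyde. They are clasped by C3a–C8a–C8, where C3a is alpha to the C3 carbinol (a latent ketone) and C8 is a CH2 on the quaternary C8a, a latent 1,3-dinucleophile.
4. The dinucleophile is stored as the cyclopropane of (1S,5R)-5-methylbicyclo[3.1.0]hexan-2-one (C3a–C8 as a temporary ring, from CBS reduction and directed Simmons–Smith reaction of 3-methylcyclopent-2-enone) and released by C–C cleavage with Me3SiI. The dialdehyde comes from dimethyl itaconate.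
5. Ring order: cyclopentane (bought), temporary cyclopropane (fixes C8a), cyclopropane opened, seven-membered ring (key step).

Key step: step 7

Remark: bromo ketone 6 is used as a mixture of C2 epimers, because C2 becomes a planar enolate carbon in step 7.

**Route**

Step 1
Reactants: 1 3-methylcyclopent-2-en-1-one
Product: 2 (R)-3-methylcyclopent-2-en-1-ol
Conditions: (S)-2-methyl-CBS-oxazaborolidine (10 mol %), BH3·SMe2, THF, −20 °C
Reagents that add atoms: none
Why: Corey–Bakshi–Shibata reduction: the oxazaborolidine–borane complex binds the ketone with the alkene side as the large group and should deliver hydride to one face only, which sets the (R)-carbinol that directs the next step.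

Step 2
Reactants: 2 (R)-3-methylcyclopent-2-en-1-ol
Product: 3 (1S,2R,5R)-5-methylbicyclo[3.1.0]hexan-2-ol
Conditions: Et2Zn, CH2I2, CH2Cl2, 0 °C
Reagents that add atoms: diiodomethane, ICI
Why: Hydroxyl-directed Simmons–Smith cyclopropanation (Furukawa reagent): the zinc alkoxide delivers the methylene to the alkene face syn to oxygen, so the carbinol configuration is relayed to the quaternary carbon (the later C8a) and the new CH2 (the later C8).

Step 3
Reactants: 3 (1S,2R,5R)-5-methylbicyclo[3.1.0]hexan-2-ol
Product: 4 (1S,5R)-5-methylbicyclo[3.1.0]hexan-2-one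
Conditions: Dess–Martin periodinane, CH2Cl2, 0 to 23 °C
Reagents that add atoms: none
Why: Dess–Martin oxidation of the secondary cyclopropyl carbinol should give the ketone without opening the ring, and the two cyclopropane stereocentres cannot epimerize because the ring is necessarily cis-fused.

Step 4
Reactants: 4 (1S,5R)-5-methylbicyclo[3.1.0]hexan-2-one
Product: 6 (3S)-2-bromo-3-(iodomethyl)-3-methylcyclopentan-1-one (both C2 epimers), via silyl enol ether 5 (not isolated)
Conditions: Me3SiI, (Me3Si)2NH (5 mol %), CH2Cl2, −78 to 0 °C; then N-bromosuccinimide, THF, −78 °C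
Reagents that add atoms: iodotrimethylsilane, C[Si](C)(C)I; N-bromosuccinimide, O=C1CCC(=O)N1Br
Why: Homo-conjugate opening of a cyclopropyl ketone by iodotrimethylsilane: iodide attacks the unsubstituted cyclopropane CH2 and breaks the external C1–C6 bond, the one aligned with the carbonyl pi system, so the silyl enol ether forms with its double bond towards the quaternary carbon and is then brominated by N-bromosuccinimide at that carbon only, while the quaternary stereocentre is not touched.

Step 5
Reactants: 7 dimethyl itaconate (dimethyl 2-methylidenebutanedioate)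
Product: 8 2-methylidenebutane-1,4-diol
Conditions: i-Bu2AlH (4.5 equiv), CH2Cl2, −78 to 0 °C
Reagents that add atoms: none
Why: Ester reduction with i-Bu2AlH: 1,2-hydride delivery should take both the saturated and the conjugated ester to the primary alcohols and leave the 1,1-disubstituted alkene alone.

Step 6
Reactants: 8 2-methylidenebutane-1,4-diol
Product: 9 2-methylidenebutanedial
Conditions: Dess–Martin periodinane (2.4 equiv), NaHCO3, CH2Cl2, 0 °C; filtered cold and used at once as a THF solution
Reagents that add atoms: none
Why: Dess–Martin oxidation under bicarbonate buffer should take both primary alcohols to aldehydes without base or acid strong enough to move the double bond into conjugation with both carbonyl groups.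

Step 7
Reactants: 6 (3S)-2-bromo-3-(iodomethyl)-3-methylcyclopentan-1-one and 9 2-methylidenebutanedial
Product: 12 (3aS,4S,7S,8aR)-4,7-dihydroxy-8a-methyl-6-methylideneoctahydroazulen-3(2H)-one, via chromium enolate 10 (not isolated), via chromium aldolate 11 (not isolated)
Conditions: CrCl2 (8 equiv), LiI (20 mol %), THF/DMF 1:1, 0 °C, 6 and 9 (1.05 equiv) added slowly; then Co(C32H16N8) (cobalt phthalocyanine, 10 mol %), 23 °C, 0.01 M; aqueous work-up
Reagents that add atoms: none
Why: Proposed new method: two CrCl2 reduce the C–Br bond of 6 quickly (halogen abstraction, then radical capture) to the regiodefined trivalent chromium enolate 10, which adds through a closed chair transition state to the saturated, more electrophilic aldehyde of 9 (bond C3a–C4) to give 11, and only then does the slower cobalt cycle turn the neopentyl-type C–I bond into a radical that CrCl2 captures as an alkylchromium, which adds 1,2 to the remaining conjugated aldehyde (bond C7–C8), so the dihalo ketone acts as a 1,3-dinucleophile and the dialdehyde as a 1,4-dielectrophile in a reductive [3+4] annulation. The closest known reactions are the chromium Reformatsky reaction of alpha-bromo ketones with aldehydes and the cobalt-catalysed alkyl variant of the Nozaki–Hiyama–Kishi reaction; their union in one flask on a dialdehyde is new. The seven-membered ring closes in the second event by 7-exo-trig attack of the C8 alkylchromium on the aldehyde carbon C7, helped by the gem-disubstituted C8a. C3a should be set by approach of the aldehyde to the enolate face anti to the larger iodomethyl arm on C8a (trans ring fusion), C4 by the anti-aldol preference of the ring-constrained (E)-enolate in the Zimmerman–Traxler chair, and C7 by placing the chromium alkoxide pseudo-equatorial, away from the 1,3-related angular methyl. The step needs site selectivity between the two aldehydes and between intra- and intermolecular alkylchromium addition: the first rests on the much faster enolate formation and on the lower electrophilicity of the alpha-branched conjugated aldehyde, the second on high dilution and on the alkylchromium forming only after free 9 has been consumed, while the C3 ketone is inert to both chromium nucleophiles.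

Step 8
Reactants: 12 (3aS,4S,7S,8aR)-4,7-dihydroxy-8a-methyl-6-methylideneoctahydroazulen-3(2H)-one
Product: 13 (3aS,4S,7S,8aR)-7-{[tert-butyl(dimethyl)silyl]oxy}-4-hydroxy-8a-methyl-6-methylideneoctahydroazulen-3(2H)-one
Conditions: t-BuMe2SiCl (1.1 equiv), imidazole, DMF, −20 to 0 °C
Reagents that add atoms: tert-butyldimethylsilyl chloride, CC(C)(C)[Si](C)(C)Cl
Why: Site-selective silyl ether formation: the allylic C7 hydroxyl is flanked by a CH2 and an sp2 carbon, whereas the C4 hydroxyl sits next to the ring-fusion methine and is hydrogen-bonded to the ketone, so the bulky silyl chloride should react at C7 first.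

Step 9
Reactants: 13 (3aS,4S,7S,8aR)-7-{[tert-butyl(dimethyl)silyl]oxy}-4-hydroxy-8a-methyl-6-methylideneoctahydroazulen-3(2H)-one
Product: 14 (3R,3aS,4S,7S,8aR)-7-{[tert-butyl(dimethyl)silyl]oxy}-8a-methyl-6-methylidene-3-(propan-2-yl)decahydroazulene-3,4-diol
Conditions: i-PrMgCl (4 equiv), LaCl3·2LiCl (1 equiv), THF, −20 to 0 °C
Reagents that add atoms: isopropylmagnesium chloride, CC(C)[Mg]Cl
Why: Lanthanum chloride-promoted Grignard addition to a hindered, enolizable ketone: after deprotonation of the C4 hydroxyl the reagent should attack the carbonyl from the face of the C3a hydrogen, opposite to the angular methyl, which sets the C3 carbinol with its hydroxyl cis to the methyl.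

Step 10
Reactants: 15 vanillic acid (4-hydroxy-3-methoxybenzoic acid)
Product: 17 4-{[tert-butyl(dimethyl)silyl]oxy}-3-methoxybenzoic acid, via silyl ester 16 (not isolated)
Conditions: t-BuMe2SiCl (2.5 equiv), imidazole, DMF, 23 °C; then AcOH/THF/H2O, 23 °C
Reagents that add atoms: tert-butyldimethylsilyl chloride, CC(C)(C)[Si](C)(C)Cl
Why: Silyl protection: both acidic groups are silylated and the much more labile silyl ester is then hydrolysed selectively, which leaves the phenol masked for the esterification.

Step 11
Reactants: 14 (3R,3aS,4S,7S,8aR)-7-{[tert-butyl(dimethyl)silyl]oxy}-8a-methyl-6-methylidene-3-(propan-2-yl)decahydroazulene-3,4-diol and 17 4-{[tert-butyl(dimethyl)silyl]oxy}-3-methoxybenzoic acid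
Product: 19 (3R,3aS,4S,7S,8aR)-7-{[tert-butyl(dimethyl)silyl]oxy}-3-hydroxy-8a-methyl-6-methylidene-3-(propan-2-yl)decahydroazulen-4-yl 4-{[tert-butyl(dimethyl)silyl]oxy}-3-methoxybenzoate, via mixed anhydride 18 (not isolated)
Conditions: 17, 2,4,6-trichlorobenzoyl chloride, Et3N, THF, 23 °C; then 14, 4-(dimethylamino)pyridine, toluene, 40 °C
Reagents that add atoms: none
Why: Yamaguchi esterification through the mixed anhydride: only the secondary C4 hydroxyl can be acylated since the C3 hydroxyl is tertiary and the C7 hydroxyl is silylated, and C4 keeps its configuration because its C–O bond is not broken.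

Step 12
Reactants: 19 (3R,3aS,4S,7S,8aR)-7-{[tert-butyl(dimethyl)silyl]oxy}-3-hydroxy-8a-methyl-6-methylidene-3-(propan-2-yl)decahydroazulen-4-yl 4-{[tert-butyl(dimethyl)silyl]oxy}-3-methoxybenzoate
Product: 20 (3R,3aS,4S,7S,8aR)-3,7-dihydroxy-8a-methyl-6-methylidene-3-(propan-2-yl)decahydroazulen-4-yl 4-hydroxy-3-methoxybenzoate (CNP0330487.1)
Conditions: n-Bu4NF (3 equiv), AcOH (3 equiv), THF, 0 to 23 °C
Reagents that add atoms: none
Why: Fluoride-induced desilylation buffered with acetic acid should free the phenol and the C7 hydroxyl in one operation without acyl migration or loss of the tertiary alcohol.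

**Compound list**

1 | 3-methylcyclopent-2-en-1-one | CC1=CC(=O)CC1 | starting material
2 | (R)-3-methylcyclopent-2-en-1-ol | O[C@H]1C=C(C)CC1 | intermediate
3 | (1S,2R,5R)-5-methylbicyclo[3.1.0]hexan-2-ol (hydroxyl cis to the cyclopropane CH2) | C[C@]12CC[C@@H](O)[C@H]1C2 | intermediate
4 | (1S,5R)-5-methylbicyclo[3.1.0]hexan-2-one | C[C@]12CCC(=O)[C@H]1C2 | intermediate
5 | (S)-{[3-(iodomethyl)-3-methylcyclopent-1-en-1-yl]oxy}(trimethyl)silane | C[Si](C)(C)OC1=C[C@@](C)(CI)CC1 | intermediate
6 | (3S)-2-bromo-3-(iodomethyl)-3-methylcyclopentan-1-one (both C2 epimers) | O=C1CC[C@](C)(CI)C1Br | intermediate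
7 | dimethyl itaconate (dimethyl 2-methylidenebutanedioate) | C=C(CC(=O)OC)C(=O)OC | starting material
8 | 2-methylidenebutane-1,4-diol | C=C(CO)CCO | intermediate
9 | 2-methylidenebutanedial | C=C(C=O)CC=O | intermediate
10 | dichloro{[(3S)-3-(iodomethyl)-3-methylcyclopent-1-en-1-yl]oxy}chromium (trivalent chromium enolate) | C[C@]1(CI)CCC(O[Cr](Cl)Cl)=C1 | intermediate
11 | trivalent chromium aldolate: dichlorochromium alkoxide of (2S,3S)-2-[(1S)-1-hydroxy-3-methylidene-4-oxobutyl]-3-(iodomethyl)-3-methylcyclopentan-1-one | C=C(C=O)C[C@H](O[Cr](Cl)Cl)[C@H]1C(=O)CC[C@]1(C)CI | intermediate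
12 | (3aS,4S,7S,8aR)-4,7-dihydroxy-8a-methyl-6-methylideneoctahydroazulen-3(2H)-one | C=C1C[C@H](O)[C@@H]2[C@](C)(CCC2=O)C[C@@H]1O | intermediate
13 | (3aS,4S,7S,8aR)-7-{[tert-butyl(dimethyl)silyl]oxy}-4-hydroxy-8a-methyl-6-methylideneoctahydroazulen-3(2H)-one | C=C1C[C@H](O)[C@@H]2[C@](C)(CCC2=O)C[C@@H]1O[Si](C)(C)C(C)(C)C | intermediate
14 | (3R,3aS,4S,7S,8aR)-7-{[tert-butyl(dimethyl)silyl]oxy}-8a-methyl-6-methylidene-3-(propan-2-yl)decahydroazulene-3,4-diol | C=C1C[C@H](O)[C@@H]2[C@](C)(CC[C@@]2(O)C(C)C)C[C@@H]1O[Si](C)(C)C(C)(C)C | intermediate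
15 | vanillic acid (4-hydroxy-3-methoxybenzoic acid) | COc1cc(C(=O)O)ccc1O | starting material
16 | tert-butyldimethylsilyl 4-{[tert-butyl(dimethyl)silyl]oxy}-3-methoxybenzoate | COc1cc(C(=O)O[Si](C)(C)C(C)(C)C)ccc1O[Si](C)(C)C(C)(C)C | intermediate
17 | 4-{[tert-butyl(dimethyl)silyl]oxy}-3-methoxybenzoic acid | COc1cc(C(=O)O)ccc1O[Si](C)(C)C(C)(C)C | intermediate
18 | 4-{[tert-butyl(dimethyl)silyl]oxy}-3-methoxybenzoic 2,4,6-trichlorobenzoic anhydride | COc1cc(C(=O)OC(=O)c2c(Cl)cc(Cl)cc2Cl)ccc1O[Si](C)(C)C(C)(C)C | intermediate
19 | (3R,3aS,4S,7S,8aR)-7-{[tert-butyl(dimethyl)silyl]oxy}-3-hydroxy-8a-methyl-6-methylidene-3-(propan-2-yl)decahydroazulen-4-yl 4-{[tert-butyl(dimethyl)silyl]oxy}-3-methoxybenzoate | C=C1C[C@H](OC(=O)c2ccc(O[Si](C)(C)C(C)(C)C)c(OC)c2)[C@@H]2[C@](C)(CC[C@@]2(O)C(C)C)C[C@@H]1O[Si](C)(C)C(C)(C)C | intermediate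
20 | (3R,3aS,4S,7S,8aR)-3,7-dihydroxy-8a-methyl-6-methylidene-3-(propan-2-yl)decahydroazulen-4-yl 4-hydroxy-3-methoxybenzoate (CNP0330487.1) | C=C1C[C@H](OC(=O)c2ccc(O)c(OC)c2)[C@@H]2[C@](C)(CC[C@@]2(O)C(C)C)C[C@@H]1O | target

**Step count**

Total step count: 12. Longest linear sequence: 9 steps (steps 1, 2, 3, 4, 7, 8, 9, 11, 12).

**Steps most likely to fail**

Step 7 (bears the label). What may go wrong: loss of site selectivity (the chromium enolate adds to the conjugated aldehyde), poor facial selectivity at C3a (cis ring fusion), or intermolecular capture of the alkylchromium by a second dialdehyde (oligomerization). Fallback: form the two bonds in two separate known reactions. Setting out from 4 and 9, iodide-induced cyclopropane opening with aldol trapping of the titanium enolate (TiCl4, n-Bu4NI, CH2Cl2, −78 °C, then 9) would give the iodo aldol (2S,3S)-2-[(1S)-1-hydroxy-3-methylidene-4-oxobutyl]-3-(iodomethyl)-3-methylcyclopentan-1-one F1. After purification, F1 would be cyclized at high dilution by the cobalt-catalysed alkyl Nozaki–Hiyama–Kishi reaction (CrCl2, cobalt phthalocyanine, DMF, 23 °C), which comes back to the route at 12.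

Step 6. What may go wrong: migration of the double bond into conjugation with both carbonyl groups (the CH2 between them is doubly activated), or oligomerization of the dialdehyde during oxidation and concentration. Fallback: never liberate both aldehydes at once. Setting out from 8, allylic-selective oxidation (MnO2, CH2Cl2) would give the lactol 3-methylideneoxolan-2-ol F2. Ring-opening thioacetalization (propane-1,3-dithiol, BF3·OEt2) would give 3-(1,3-dithian-2-yl)but-3-en-1-ol F3, and Dess–Martin oxidation would give 3-(1,3-dithian-2-yl)but-3-enal F4, which has one free aldehyde only. Chromium Reformatsky coupling of 6 with F4 (CrCl2, LiI, THF) would give (2S,3S)-2-[(1S)-3-(1,3-dithian-2-yl)-1-hydroxybut-3-en-1-yl]-3-(iodomethyl)-3-methylcyclopentan-1-one F5. Dithiane hydrolysis (MeI, CaCO3, aqueous MeCN) would give the iodo aldol F1 described above, and its alkylchromium ring closure comes back to the route at 12.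

Step 9. What may go wrong: enolization of the hindered ketone or hydride transfer from the isopropyl Grignard reagent instead of addition, or retro-aldol opening of the magnesium aldolate. Fallback: a non-basic samarium Barbier reaction. Setting out from 13, 2-iodopropane and SmI2 (THF/HMPA, 23 °C) would generate the organosamarium in the presence of the ketone and should give 14 directly; this fallback makes no new compound (F0).

Further compounds
F1 | step 7 | (2S,3S)-2-[(1S)-1-hydroxy-3-methylidene-4-oxobutyl]-3-(iodomethyl)-3-methylcyclopentan-1-one | C=C(C=O)C[C@H](O)[C@H]1C(=O)CC[C@]1(C)CI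
F2 | step 6 | 3-methylideneoxolan-2-ol (racemic lactol) | C=C1CCOC1O
F3 | step 6 | 3-(1,3-dithian-2-yl)but-3-en-1-ol | C=C(CCO)C1SCCCS1
F4 | step 6 | 3-(1,3-dithian-2-yl)but-3-enal | C=C(CC=O)C1SCCCS1
F5 | step 6 | (2S,3S)-2-[(1S)-3-(1,3-dithian-2-yl)-1-hydroxybut-3-en-1-yl]-3-(iodomethyl)-3-methylcyclopentan-1-one | C=C(C1SCCCS1)C[C@H](O)[C@H]1C(=O)CC[C@]1(C)CI
F0 | step 9 | none | none
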